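**Retrosynthetic overview** (labels: ring A = O1, C2 (C=O), C3, C4, C5; side chain C1′ (exocyclic =CH) to C10′)

1. Target 22 comes from triol 20 by benzoylation at O10′ and acetylation at O3′ and O4; 20 comes from the trisilylated lactone 19.
2. The strategy rests on ring A being an (E)-α-alkylidene γ-lactone: O1–C2 and C2–C3 are made together from the C5 hydroxyl, CO and a C3≡C1′ alkyne (18 → 19). This is the only ring closure of the route, and syn addition gives the E C3=C1′ alkene.
3. Precursor 18 is cut at C1′–C2′: the lithium acetylide of enyne acetonide 7 opens the (S)-alkenyl epoxide 13 at its CH2.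
4. 7 comes from 2,3-O-isopropylidene-D-erythronolactone 1 (erythrose C1 becomes alkyne carbon C3, C2 becomes C4, C3 becomes C5, C4 becomes the isobutenyl CH). 13 comes from nerol 8 (Z alkene kept; E-selective allylic oxidation, methylene transfer, hydrolytic kinetic resolution for C3′).
5. O4 is capped as a TBS ether before the carbonylation, because a free 3-alkyne-1,2-diol is prone to cyclodehydration to a furan under divalent palladium. O3′ carries TIPS so that it outlasts acetonide cleavage, and O10′ carries TBDPS.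

Key step: step 14

Remark: the sense of the kinetic resolution (the S,S catalyst leaving the S epoxide) is assumed to follow that of simple monosubstituted epoxides, which have the same priority order at the stereocentre.

**Route**

Step 1
Reactants: 1 2,3-O-isopropylidene-D-erythronolactone
Product: 2 2,3-O-isopropylidene-D-erythrofuranose (cis-fused lactol, anomer mixture)
Conditions: i-Bu2AlH (1.1 equiv), CH2Cl2, −78 °C
Reagents that add atoms: none
Why: Half-reduction of a lactone with i-Bu2AlH at −78 °C stops at the aluminium hemiacetalate, which gives the lactol on work-up and leaves both stereocentres untouched.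

Step 2
Reactants: 2 2,3-O-isopropylidene-D-erythrofuranose
Product: 3 [(4R,5S)-5-ethynyl-2,2-dimethyl-1,3-dioxolan-4-yl]methanol
Conditions: dimethyl (1-diazo-2-oxopropyl)phosphonate, K2CO3, MeOH, rt → 50 °C
Reagents that add atoms: dimethyl (1-diazo-2-oxopropyl)phosphonate, CC(=O)C(=[N+]=[N-])P(=O)(OC)OC
Why: Ohira–Bestmann (Seyferth–Gilbert) homologation of the open-chain aldehyde tautomer turns C1 into a terminal alkyne, and since unreacted material rests as the cis-fused lactol the α-stereocentre should not drift into the trans-dioxolane series.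

Step 3
Reactants: 3 [(4R,5S)-5-ethynyl-2,2-dimethyl-1,3-dioxolan-4-yl]methanol
Product: 4 (4S,5S)-5-ethynyl-2,2-dimethyl-1,3-dioxolane-4-carbaldehyde
Conditions: Dess–Martin periodinane, CH2Cl2, 0 °C → rt; used crude
Reagents that add atoms: none
Why: Dess–Martin oxidation of the primary alcohol is non-basic, so the epimerisable cis-aldehyde should be obtained intact and is carried on at once.

Step 4
Reactants: 4 (4S,5S)-5-ethynyl-2,2-dimethyl-1,3-dioxolane-4-carbaldehyde; 5 isopropyltriphenylphosphonium iodide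
Product: 7 (4S,5R)-4-ethynyl-2,2-dimethyl-5-(2-methylprop-1-en-1-yl)-1,3-dioxolane, via isopropylidene ylide 6 (not isolated)
Conditions: 5, KN(SiMe3)2, THF, 0 °C; then 4, −78 → 0 °C
Reagents that add atoms: none
Why: Wittig olefination with the symmetrical, non-stabilised isopropylidene ylide raises no E/Z question, and at −78 °C carbonyl addition should outrun enolisation of the α-alkoxy aldehyde, so both chiral-pool stereocentres are retained.

Step 5
Reactants: 8 nerol
Product: 9 tert-butyl{[(2Z)-3,7-dimethylocta-2,6-dien-1-yl]oxy}diphenylsilane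
Conditions: TBDPSCl, imidazole, CH2Cl2, 0 °C → rt
Reagents that add atoms: tert-butyl(chloro)diphenylsilane, CC(C)(C)[Si](Cl)(c1ccccc1)c1ccccc1
Why: Imidazole-promoted silylation of the primary allylic alcohol is routine, and the TBDPS ether should last through every later step up to fluoride.

Step 6
Reactants: 9 tert-butyl{[(2Z)-3,7-dimethylocta-2,6-dien-1-yl]oxy}diphenylsilane
Product: 10 (2E,6Z)-8-[(tert-butyldiphenylsilyl)oxy]-2,6-dimethylocta-2,6-dien-1-ol
Conditions: SeO2 (cat.), t-BuOOH, salicylic acid (cat.), CH2Cl2, rt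
Reagents that add atoms: selenium dioxide (oxygen carrier), O=[Se]=O; tert-butyl hydroperoxide (terminal oxidant), CC(C)(C)OO
Why: Catalytic SeO2 allylic oxidation (ene reaction, then [2,3]-sigmatropic shift) hydroxylates the E-methyl group of the distal, more electron-rich trisubstituted alkene, which fixes the E geometry of the later C4′=C5′ alkene and leaves the Z alkene of nerol alone.

Step 7
Reactants: 10 (2E,6Z)-8-[(tert-butyldiphenylsilyl)oxy]-2,6-dimethylocta-2,6-dien-1-ol
Product: 11 (2E,6Z)-8-[(tert-butyldiphenylsilyl)oxy]-2,6-dimethylocta-2,6-dienal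
Conditions: MnO2, CH2Cl2, rt
Reagents that add atoms: none
Why: MnO2 oxidation is selective for the allylic alcohol, converges any enal already formed in step 6, and does not isomerise the alkenes.

Step 8
Reactants: 11 (2E,6Z)-8-[(tert-butyldiphenylsilyl)oxy]-2,6-dimethylocta-2,6-dienal
Product: 12 rac-tert-butyl{[(2Z,6E)-3-methyl-7-(oxiran-2-yl)octa-2,6-dien-1-yl]oxy}diphenylsilane
Conditions: trimethylsulfonium iodide, n-BuLi, THF, −10 °C; then 11, −10 °C → rt
Reagents that add atoms: trimethylsulfonium iodide, C[S+](C)C.[I-]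
Why: Corey–Chaykovsky methylene transfer from dimethylsulfonium methylide proceeds by 1,2-addition to the enal carbonyl and ring closure, giving the alkenyl epoxide as a racemate.

Step 9
Reactants: 12 rac-tert-butyl{[(2Z,6E)-3-methyl-7-(oxiran-2-yl)octa-2,6-dien-1-yl]oxy}diphenylsilane
Product: 13 tert-butyl({(2Z,6E)-3-methyl-7-[(2S)-oxiran-2-yl]octa-2,6-dien-1-yl}oxy)diphenylsilane
Conditions: (S,S)-(salen)Co(OAc) (1 mol%; trivalent cobalt; salen = N,N′-bis(3,5-di-tert-butylsalicylidene)cyclohexane-1,2-diaminate), H2O (0.55 equiv), THF, 0 °C → rt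
Reagents that add atoms: none
Why: Jacobsen hydrolytic kinetic resolution of a terminal epoxide, in which the catalyst hydrolyses the (R)-epoxide at its CH2 and leaves the (S)-epoxide, sets the C3′ stereocentre under catalyst control.

Step 10
Reactants: 7 (4S,5R)-4-ethynyl-2,2-dimethyl-5-(2-methylprop-1-en-1-yl)-1,3-dioxolane; 13 tert-butyl({(2Z,6E)-3-methyl-7-[(2S)-oxiran-2-yl]octa-2,6-dien-1-yl}oxy)diphenylsilane
Product: 15 (4R,5E,9Z)-11-[(tert-butyldiphenylsilyl)oxy]-1-[(4S,5R)-2,2-dimethyl-5-(2-methylprop-1-en-1-yl)-1,3-dioxolan-4-yl]-5,9-dimethylundeca-5,9-dien-1-yn-4-ol, via lithium acetylide 14 (not isolated)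
Conditions: 7, n-BuLi, THF, −78 → 0 °C; DMPU, then 13, 0 °C → rt
Reagents that add atoms: none
Why: SN2 opening of a terminal epoxide by a lithium acetylide in a dipolar aprotic medium should occur at the unhindered CH2, no Lewis acid being used so that the allylic C–O bond is not activated, and the carbinol carbon is not touched (its descriptor changes from S to R through the priority rules only).

Step 11
Reactants: 15 (4R,5E,9Z)-11-[(tert-butyldiphenylsilyl)oxy]-1-[(4S,5R)-2,2-dimethyl-5-(2-methylprop-1-en-1-yl)-1,3-dioxolan-4-yl]-5,9-dimethylundeca-5,9-dien-1-yn-4-ol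
Product: 16 the O4-triisopropylsilyl ether of 15
Conditions: TIPSOTf, 2,6-lutidine, CH2Cl2, −78 → 0 °C
Reagents that add atoms: triisopropylsilyl trifluoromethanesulfonate, CC(C)[Si](OS(=O)(=O)C(F)(F)F)(C(C)C)C(C)C
Why: Silylation of a hindered secondary alcohol with a silyl triflate and a hindered base is reliable, and TIPS is chosen because it should survive the acid of step 12 and the traces of HCl in step 14.

Step 12
Reactants: 16 the O4-triisopropylsilyl ether of 15
Product: 17 (4R,5S,9R,10E,14Z)-16-[(tert-butyldiphenylsilyl)oxy]-2,10,14-trimethyl-9-[(triisopropylsilyl)oxy]hexadeca-2,10,14-trien-6-yne-4,5-diol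
Conditions: p-TsOH·H2O (10 mol%), MeOH, 0 °C → rt
Reagents that add atoms: none
Why: Acid-catalysed transacetalisation removes the isopropylidene group as 2,2-dimethoxypropane without breaking a C–O bond at either stereocentre, and the TIPS and TBDPS ethers should tolerate catalytic acid.

Step 13
Reactants: 17 (4R,5S,9R,10E,14Z)-16-[(tert-butyldiphenylsilyl)oxy]-2,10,14-trimethyl-9-[(triisopropylsilyl)oxy]hexadeca-2,10,14-trien-6-yne-4,5-diol
Product: 18 (4R,5S,9R,10E,14Z)-5-[(tert-butyldimethylsilyl)oxy]-16-[(tert-butyldiphenylsilyl)oxy]-2,10,14-trimethyl-9-[(triisopropylsilyl)oxy]hexadeca-2,10,14-trien-6-yn-4-ol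
Conditions: TBSCl (1.1 equiv), imidazole, DMF, 0 °C
Reagents that add atoms: tert-butyl(chloro)dimethylsilane, CC(C)(C)[Si](C)(C)Cl
Why: Sterically controlled monosilylation should take the propargylic hydroxyl, which is flanked by the slim alkyne, before the allylic hydroxyl shielded by the 2-methylpropenyl group, and once it is silylated the neighbour is too hindered to follow.

Step 14
Reactants: 18 (4R,5S,9R,10E,14Z)-5-[(tert-butyldimethylsilyl)oxy]-16-[(tert-butyldiphenylsilyl)oxy]-2,10,14-trimethyl-9-[(triisopropylsilyl)oxy]hexadeca-2,10,14-trien-6-yn-4-ol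
Product: 19 (3E,4S,5R)-4-[(tert-butyldimethylsilyl)oxy]-3-{(3R,4E,8Z)-10-[(tert-butyldiphenylsilyl)oxy]-4,8-dimethyl-3-[(triisopropylsilyl)oxy]deca-4,8-dien-1-ylidene}-5-(2-methylprop-1-en-1-yl)oxolan-2-one
Conditions: PdCl2 (10 mol%), SnCl2 (10 mol%), PPh3 (20 mol%), CO (7 atm), MeCN–THF, 70 °C
Reagents that add atoms: carbon monoxide, [C-]#[O+]
Why: Divalent palladium, CO and the C5 hydroxyl should give an alkoxycarbonylpalladium species, the tethered alkyne inserts syn into its Pd–C bond, and protonolysis of the alkenyl–Pd bond by the HCl released at the outset returns the catalyst; the closest known reaction type is the PdCl2/SnCl2/PPh3-catalysed cyclocarbonylation of homopropargylic alcohols, internal alkynes included, to (E)-α-alkylidene-γ-butyrolactones. Ring A closes in the 5-exo-dig mode with C2 delivered to C3, and a six-membered endo closure is excluded because an intramolecular syn insertion cannot place a trans double bond in that ring. No stereocentre is created: the E geometry of C3=C1′ follows from syn addition, which leaves H cis to the carbonyl, and C4, C5 and C3′ are spectators. The step needs site selectivity among the oxygens and freedom from palladium allyl or propargyl chemistry, and the substrate secures both because only O5 is free, O4 and O3′ are silylated (O3′ could otherwise close a rival lactone on C1′, and a free O4 would open the way to a furan), and no allylic or propargylic ester is present. Phosphine and CO on palladium should hold back the electrophilic anti-oxypalladation that leads to dihydrofurans, and the hydrogen-free conditions spare the three alkenes.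

Step 15
Reactants: 19 the trisilylated lactone
Product: 20 (3E,4S,5R)-3-[(3R,4E,8Z)-3,10-dihydroxy-4,8-dimethyldeca-4,8-dien-1-ylidene]-4-hydroxy-5-(2-methylprop-1-en-1-yl)oxolan-2-one
Conditions: Bu4NF, AcOH, THF, 0 °C → 40 °C
Reagents that add atoms: none
Why: Fluoride-mediated desilylation removes the TBS, TIPS and TBDPS groups, the acetic acid buffer keeping the medium mild for the lactone, and the E alkene geometry keeps the C3′ hydroxyl from reaching the lactone carbonyl.

Step 16
Reactants: 20 the triol lactone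
Product: 21 (2Z,6E,8R)-8-hydroxy-10-[(3E,4S,5R)-4-hydroxy-5-(2-methylprop-1-en-1-yl)-2-oxooxolan-3-ylidene]-3,7-dimethyldeca-2,6-dien-1-yl benzoate
Conditions: BzCl (1.05 equiv), 2,4,6-collidine, CH2Cl2, −78 → −20 °C
Reagents that add atoms: benzoyl chloride, O=C(Cl)c1ccccc1
Why: Kinetically controlled acylation with one equivalent of benzoyl chloride and a hindered base at low temperature should pick the primary allylic hydroxyl over the two hindered secondary ones.

Step 17
Reactants: 21 the primary benzoate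
Product: 22 the target, (2Z,6E,8R)-8-acetoxy-10-[(3E,4S,5R)-4-acetoxy-5-(2-methylprop-1-en-1-yl)-2-oxooxolan-3-ylidene]-3,7-dimethyldeca-2,6-dien-1-yl benzoate
Conditions: Ac2O, pyridine, DMAP (cat.), CH2Cl2, 0 °C → rt
Reagents that add atoms: acetic anhydride, CC(=O)OC(C)=O
Why: DMAP-catalysed acetylation esterifies both remaining secondary hydroxyls under conditions too weakly basic to trigger vinylogous elimination of the C4 acetate.

**Compound list**

1 | 2,3-O-isopropylidene-D-erythronolactone | O=C1OC[C@H]2OC(C)(C)O[C@@H]12 | starting material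
2 | 2,3-O-isopropylidene-D-erythrofuranose (anomer mixture) | OC1OC[C@H]2OC(C)(C)O[C@@H]12 | intermediate
3 | [(4R,5S)-5-ethynyl-2,2-dimethyl-1,3-dioxolan-4-yl]methanol | C#C[C@@H]1OC(C)(C)O[C@@H]1CO | intermediate
4 | (4S,5S)-5-ethynyl-2,2-dimethyl-1,3-dioxolane-4-carbaldehyde | C#C[C@@H]1OC(C)(C)O[C@@H]1C=O | intermediate
5 | isopropyltriphenylphosphonium iodide | CC(C)[P+](c1ccccc1)(c1ccccc1)c1ccccc1.[I-] | starting material
6 | propan-2-ylidene(triphenyl)phosphorane | CC(C)=P(c1ccccc1)(c1ccccc1)c1ccccc1 | intermediate (not isolated)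
7 | (4S,5R)-4-ethynyl-2,2-dimethyl-5-(2-methylprop-1-en-1-yl)-1,3-dioxolane | C#C[C@@H]1OC(C)(C)O[C@@H]1C=C(C)C | intermediate
8 | nerol | CC(C)=CCC/C(C)=C\CO | starting material
9 | tert-butyl{[(2Z)-3,7-dimethylocta-2,6-dien-1-yl]oxy}diphenylsilane | CC(C)=CCC/C(C)=C\CO[Si](c1ccccc1)(c1ccccc1)C(C)(C)C | intermediate
10 | (2E,6Z)-8-[(tert-butyldiphenylsilyl)oxy]-2,6-dimethylocta-2,6-dien-1-ol | OC/C(C)=C/CC/C(C)=C\CO[Si](c1ccccc1)(c1ccccc1)C(C)(C)C | intermediate
11 | (2E,6Z)-8-[(tert-butyldiphenylsilyl)oxy]-2,6-dimethylocta-2,6-dienal | O=C/C(C)=C/CC/C(C)=C\CO[Si](c1ccccc1)(c1ccccc1)C(C)(C)C | intermediate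
12 | rac-tert-butyl{[(2Z,6E)-3-methyl-7-(oxiran-2-yl)octa-2,6-dien-1-yl]oxy}diphenylsilane | C1OC1/C(C)=C/CC/C(C)=C\CO[Si](c1ccccc1)(c1ccccc1)C(C)(C)C | intermediate
13 | tert-butyl({(2Z,6E)-3-methyl-7-[(2S)-oxiran-2-yl]octa-2,6-dien-1-yl}oxy)diphenylsilane | C1O[C@H]1/C(C)=C/CC/C(C)=C\CO[Si](c1ccccc1)(c1ccccc1)C(C)(C)C | intermediate
14 | lithium acetylide of 7 | [Li]C#C[C@@H]1OC(C)(C)O[C@@H]1C=C(C)C | intermediate (not isolated)
15 | (4R,5E,9Z)-11-[(tert-butyldiphenylsilyl)oxy]-1-[(4S,5R)-2,2-dimethyl-5-(2-methylprop-1-en-1-yl)-1,3-dioxolan-4-yl]-5,9-dimethylundeca-5,9-dien-1-yn-4-ol | O[C@H](CC#C[C@@H]1OC(C)(C)O[C@@H]1C=C(C)C)/C(C)=C/CC/C(C)=C\CO[Si](c1ccccc1)(c1ccccc1)C(C)(C)C | intermediate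
16 | O4-triisopropylsilyl ether of 15 | CC(C)[Si](C(C)C)(C(C)C)O[C@H](CC#C[C@@H]1OC(C)(C)O[C@@H]1C=C(C)C)/C(C)=C/CC/C(C)=C\CO[Si](c1ccccc1)(c1ccccc1)C(C)(C)C | intermediate
17 | (4R,5S,9R,10E,14Z)-16-[(tert-butyldiphenylsilyl)oxy]-2,10,14-trimethyl-9-[(triisopropylsilyl)oxy]hexadeca-2,10,14-trien-6-yne-4,5-diol | CC(C)[Si](C(C)C)(C(C)C)O[C@H](CC#C[C@H](O)[C@H](O)C=C(C)C)/C(C)=C/CC/C(C)=C\CO[Si](c1ccccc1)(c1ccccc1)C(C)(C)C | intermediate
18 | (4R,5S,9R,10E,14Z)-5-[(tert-butyldimethylsilyl)oxy]-16-[(tert-butyldiphenylsilyl)oxy]-2,10,14-trimethyl-9-[(triisopropylsilyl)oxy]hexadeca-2,10,14-trien-6-yn-4-ol | CC(C)[Si](C(C)C)(C(C)C)O[C@H](CC#C[C@H](O[Si](C)(C)C(C)(C)C)[C@H](O)C=C(C)C)/C(C)=C/CC/C(C)=C\CO[Si](c1ccccc1)(c1ccccc1)C(C)(C)C | intermediate (key-step precursor)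
19 | (3E,4S,5R)-4-[(tert-butyldimethylsilyl)oxy]-3-{(3R,4E,8Z)-10-[(tert-butyldiphenylsilyl)oxy]-4,8-dimethyl-3-[(triisopropylsilyl)oxy]deca-4,8-dien-1-ylidene}-5-(2-methylprop-1-en-1-yl)oxolan-2-one | CC(C)[Si](C(C)C)(C(C)C)O[C@H](C/C=C1/C(=O)O[C@H](C=C(C)C)[C@H]1O[Si](C)(C)C(C)(C)C)/C(C)=C/CC/C(C)=C\CO[Si](c1ccccc1)(c1ccccc1)C(C)(C)C | intermediate (key-step product)
20 | (3E,4S,5R)-3-[(3R,4E,8Z)-3,10-dihydroxy-4,8-dimethyldeca-4,8-dien-1-ylidene]-4-hydroxy-5-(2-methylprop-1-en-1-yl)oxolan-2-one | O[C@H](C/C=C1/C(=O)O[C@H](C=C(C)C)[C@H]1O)/C(C)=C/CC/C(C)=C\CO | intermediate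
21 | (2Z,6E,8R)-8-hydroxy-10-[(3E,4S,5R)-4-hydroxy-5-(2-methylprop-1-en-1-yl)-2-oxooxolan-3-ylidene]-3,7-dimethyldeca-2,6-dien-1-yl benzoate | O[C@H](C/C=C1/C(=O)O[C@H](C=C(C)C)[C@H]1O)/C(C)=C/CC/C(C)=C\COC(=O)c1ccccc1 | intermediate
22 | (2Z,6E,8R)-8-acetoxy-10-[(3E,4S,5R)-4-acetoxy-5-(2-methylprop-1-en-1-yl)-2-oxooxolan-3-ylidene]-3,7-dimethyldeca-2,6-dien-1-yl benzoate | CC(=O)O[C@H](C/C=C1/C(=O)O[C@H](C=C(C)C)[C@H]1OC(C)=O)/C(C)=C/CC/C(C)=C\COC(=O)c1ccccc1 | target

**Count**

Total step count: 17. Longest linear sequence: 13 steps (nerol 8 to target 22, steps 5 to 17).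

**Steps most likely to fail**

Step 14. The internal, doubly branched alkyne may insert too slowly into the alkoxycarbonyl–palladium bond. Electrophilic cycloisomerisation of the alkynol (5-endo attack of O5, leading to a dihydrofuran or, after loss of silanol, a furan) or acid-induced loss of silyl groups on prolonged heating could then take over. The fallback builds the same two bonds stepwise through an alkenyl iodide and sets out from diol 17. Palladium-catalysed syn hydrostannation (Bu3SnH, PdCl2(PPh3)2, THF, 0 °C) should place tin on the alkyne carbon next to the propargylic carbinol and give (4R,5R,6E,9R,10E,14Z)-16-[(tert-butyldiphenylsilyl)oxy]-2,10,14-trimethyl-6-(tributylstannyl)-9-[(triisopropylsilyl)oxy]hexadeca-2,6,10,14-tetraene-4,5-diol F1. Iodine in CH2Cl2 at 0 °C should exchange tin for iodine with retention and give the corresponding 6-iodo tetraene diol F2. Carbonylative lactonisation (Pd(PPh3)4, CO 1 atm, Et3N, MeCN–THF, 50 °C) passes through an acylpalladium species that only O5 can trap in a five-membered ring, and should give (3E,4S,5R)-3-{(3R,4E,8Z)-10-[(tert-butyldiphenylsilyl)oxy]-4,8-dimethyl-3-[(triisopropylsilyl)oxy]deca-4,8-dien-1-ylidene}-4-hydroxy-5-(2-methylprop-1-en-1-yl)oxolan-2-one F3 with the same E alkene. Bu4NF/AcOH then removes both silyl groups, and the route is rejoined at triol 20.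

Step 10. The acetylide may attack the allylic epoxide carbon or the alkene terminus (SN2′), or the opening may be so slow that the basic medium degrades the epoxide. The fallback replaces the epoxide by a primary triflate, whose substitution site is unambiguous, and sets out from racemic epoxide 12. Resolution with the enantiomeric catalyst, (R,R)-(salen)Co(OAc) and 0.45 equiv of water, should deliver the hydrolysis product (2S,3E,7Z)-9-[(tert-butyldiphenylsilyl)oxy]-3,7-dimethylnona-3,7-diene-1,2-diol F4. PivCl/pyridine at 0 °C should acylate the primary hydroxyl to give the 1-pivalate F5, and TIPSOTf/2,6-lutidine should give the 1-pivalate 2-triisopropylsilyl ether F6. i-Bu2AlH at −78 °C should remove the pivalate to give (2S,3E,7Z)-9-[(tert-butyldiphenylsilyl)oxy]-3,7-dimethyl-2-[(triisopropylsilyl)oxy]nona-3,7-dien-1-ol F7. Tf2O/2,6-lutidine at −78 °C should give its trifluoromethanesulfonate F8, which is alkylated without purification by lithium acetylide 14 in THF–DMPU at −78 → −20 °C. The route is rejoined at TIPS ether 16.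

Step 4. The basic ylide may epimerise the cis-dioxolane aldehyde to the trans series, or enolise it so that olefination stalls. The fallback uses a non-basic stabilised ylide and then removes the extra oxygen, and sets out from aldehyde 4. Ph3P=C(CH3)CO2Et in CH2Cl2 at rt should give ethyl (2E)-3-[(4R,5S)-5-ethynyl-2,2-dimethyl-1,3-dioxolan-4-yl]-2-methylprop-2-enoate F9. i-Bu2AlH at −78 °C should give (2E)-3-[(4R,5S)-5-ethynyl-2,2-dimethyl-1,3-dioxolan-4-yl]-2-methylprop-2-en-1-ol F10. CBr4/PPh3 at 0 °C should give (4S,5R)-4-ethynyl-5-[(1E)-3-bromo-2-methylprop-1-en-1-yl]-2,2-dimethyl-1,3-dioxolane F11, and direct hydride displacement with LiBHEt3 in THF at −78 → 0 °C converts CH2Br into CH3. The route is rejoined at enyne acetonide 7.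

**Further compounds**

F1 | step 14 | (4R,5R,6E,9R,10E,14Z)-16-[(tert-butyldiphenylsilyl)oxy]-2,10,14-trimethyl-6-(tributylstannyl)-9-[(triisopropylsilyl)oxy]hexadeca-2,6,10,14-tetraene-4,5-diol | CC(C)[Si](C(C)C)(C(C)C)O[C@H](C/C=C(/[Sn](CCCC)(CCCC)CCCC)[C@H](O)[C@H](O)C=C(C)C)/C(C)=C/CC/C(C)=C\CO[Si](c1ccccc1)(c1ccccc1)C(C)(C)C
F2 | step 14 | (4R,5R,6E,9R,10E,14Z)-16-[(tert-butyldiphenylsilyl)oxy]-6-iodo-2,10,14-trimethyl-9-[(triisopropylsilyl)oxy]hexadeca-2,6,10,14-tetraene-4,5-diol | CC(C)[Si](C(C)C)(C(C)C)O[C@H](C/C=C(/I)[C@H](O)[C@H](O)C=C(C)C)/C(C)=C/CC/C(C)=C\CO[Si](c1ccccc1)(c1ccccc1)C(C)(C)C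
F3 | step 14 | (3E,4S,5R)-3-{(3R,4E,8Z)-10-[(tert-butyldiphenylsilyl)oxy]-4,8-dimethyl-3-[(triisopropylsilyl)oxy]deca-4,8-dien-1-ylidene}-4-hydroxy-5-(2-methylprop-1-en-1-yl)oxolan-2-one | CC(C)[Si](C(C)C)(C(C)C)O[C@H](C/C=C1/C(=O)O[C@H](C=C(C)C)[C@H]1O)/C(C)=C/CC/C(C)=C\CO[Si](c1ccccc1)(c1ccccc1)C(C)(C)C
F4 | step 10 | (2S,3E,7Z)-9-[(tert-butyldiphenylsilyl)oxy]-3,7-dimethylnona-3,7-diene-1,2-diol | OC[C@@H](O)/C(C)=C/CC/C(C)=C\CO[Si](c1ccccc1)(c1ccccc1)C(C)(C)C
F5 | step 10 | (2S,3E,7Z)-9-[(tert-butyldiphenylsilyl)oxy]-2-hydroxy-3,7-dimethylnona-3,7-dien-1-yl 2,2-dimethylpropanoate | CC(C)(C)C(=O)OC[C@@H](O)/C(C)=C/CC/C(C)=C\CO[Si](c1ccccc1)(c1ccccc1)C(C)(C)C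
F6 | step 10 | (2S,3E,7Z)-9-[(tert-butyldiphenylsilyl)oxy]-3,7-dimethyl-2-[(triisopropylsilyl)oxy]nona-3,7-dien-1-yl 2,2-dimethylpropanoate | CC(C)(C)C(=O)OC[C@@H](O[Si](C(C)C)(C(C)C)C(C)C)/C(C)=C/CC/C(C)=C\CO[Si](c1ccccc1)(c1ccccc1)C(C)(C)C
F7 | step 10 | (2S,3E,7Z)-9-[(tert-butyldiphenylsilyl)oxy]-3,7-dimethyl-2-[(triisopropylsilyl)oxy]nona-3,7-dien-1-ol | OC[C@@H](O[Si](C(C)C)(C(C)C)C(C)C)/C(C)=C/CC/C(C)=C\CO[Si](c1ccccc1)(c1ccccc1)C(C)(C)C
F8 | step 10 | (2S,3E,7Z)-9-[(tert-butyldiphenylsilyl)oxy]-3,7-dimethyl-2-[(triisopropylsilyl)oxy]nona-3,7-dien-1-yl trifluoromethanesulfonate | FC(F)(F)S(=O)(=O)OC[C@@H](O[Si](C(C)C)(C(C)C)C(C)C)/C(C)=C/CC/C(C)=C\CO[Si](c1ccccc1)(c1ccccc1)C(C)(C)C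
F9 | step 4 | ethyl (2E)-3-[(4R,5S)-5-ethynyl-2,2-dimethyl-1,3-dioxolan-4-yl]-2-methylprop-2-enoate | C#C[C@@H]1OC(C)(C)O[C@@H]1/C=C(\C)C(=O)OCC
F10 | step 4 | (2E)-3-[(4R,5S)-5-ethynyl-2,2-dimethyl-1,3-dioxolan-4-yl]-2-methylprop-2-en-1-ol | C#C[C@@H]1OC(C)(C)O[C@@H]1/C=C(\C)CO
F11 | step 4 | (4S,5R)-4-ethynyl-5-[(1E)-3-bromo-2-methylprop-1-en-1-yl]-2,2-dimethyl-1,3-dioxolane | C#C[C@@H]1OC(C)(C)O[C@@H]1/C=C(\C)CBr
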